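Two chemists argue over this flask.

| flask | starting material | free catalyst | time |
|---|---|---|---|
| epsilon | 120 mM | 1.20 mM |  |
| gamma | 60.0 mM | 1.20 mM |  |
| zeta | 180 mM | 1.20 mM |  |
| eta | 40.0 mM | 0.600 mM | 5.5 min |

| run | time / min | [product] / mM |
|---|---|---|
| epsilon run | 0.69 | 13.1 |
| epsilon run | 1.4 | 24.4 |
| epsilon run | 2.1 | 34.6 |
| epsilon run | 2.8 | 44.4 |
| epsilon run | 3.4 | 51.0 |
| epsilon run | 4.1 | 58.6 |
| epsilon run | 4.8 | 63.8 |
| epsilon run | 5.5 | 69.8 |
| gamma run | 0.69 | 6.9 |
| gamma run | 1.4 | 14.2 |
| gamma run | 2.1 | 19.7 |
| gamma run | 2.8 | 24.5 |
| gamma run | 3.4 | 28.4 |
| gamma run | 4.1 | 32.5 |
| gamma run | 4.8 | 35.7 |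
| gamma run | 5.5 | 38.3 |
| zeta run | 0.69 | 17.5 |
| zeta run | 1.4 | 33.5 |
| zeta run | 2.1 | 48.6 |
| zeta run | 2.8 | 60.1 |
| zeta run | 3.4 | 69.4 |
| zeta run | 4.1 | 78.6 |
| zeta run | 4.8 | 87.2 |
| zeta run | 5.5 | 93.3 |

(each reading ± 0.4 mM)

- the power of [starting material] that the first rate follows, about the charge of the epsilon run; measure it at two percent of starting material made into product (one fixed amount of product, the same in the runs compared)
- the gamma run starts with 60.0 mM less of starting material than the epsilon run, and with no product. Compared where both hold the same amount of starting material, once fifteen percent of what the gamma run was charged with has turned into product, is the gamma run faster, slower or alike (within a tenth)?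
- product in the eta run at 5.5 min, as a share of the starting material charged

- Overall: starting material -> product, with free catalyst as catalyst.
- Constant volume, constant temperature.
- A reading of a species includes what of it is bound.
- An order is taken over about fifteen percent of the charge, up and down.

Ana holds that one curve of rate against starting material serves every run with the same free catalyst, whatever the run has been through. Her numbers: up to 1.4 min, the epsilon run averages 17.4 mM/min and the gamma run 10.1 mM/min. So twice the charge gives a rate ratio of 1.72, a power of 0.785. That bent curve, she says, slows each run as it goes, and the gamma and epsilon runs are alike at equal starting material.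

Ben holds that a run's past counts. The asked amount lies near the first reading of the gamma run and near the last of the epsilon run, and there the epsilon readings rise by only 8.00 mM/min, slower than the gamma run's 10.1 mM/min. By its last reading the epsilon run stands at 13.0 M·s of product exposure, the area under the product curve up to that time. The gamma run has 0.143 M·s at its first reading, far less. If the catalyst wears with exposure, the logarithm of the rate ratio over the exposure gap gives a loss of 1.11 /M/min, read from these readings.

My own rough reckoning on Ben's side for the eta run assumes the rate follows free catalyst and that the share turned at a given time does not change with the charge. With half the catalyst, 5.5 min matches the gamma run at 2.75 min, and that run's nearest reading has turned 40.8 %. Scaling its curve gives the eta run an estimated exposure of 2.96 M·s, so the estimated loss of free catalyst there is a small correction of 5.48 %.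

The forecast sides with Ben: 0.77, faster and 40 %, below my share. Its words are “So gamma is faster, which points to product inhibition or catalyst loss.”

The flask gives 0.77, faster with a ratio of 1.5, and 42.4 %.

    free catalyst + starting material → product + free catalyst (199.8 /M/min)
    free catalyst + product → spent catalyst + product (1.842 /M/min)
    2 starting material ⇌ idle substrate dimer, settled at all times (2.930 /M)

The gamma run leads because product turns free catalyst into spent catalyst: with that step removed, the ratio falls from 1.5 to 1.0, which is Ana's answer. Carried through the exposure gap, the constant of that step gives an estimated ratio of 1.48. Ana's view comes close in the eta run, whose estimated exposure of 2.96 M·s reckons out at 8.69 % of its free catalyst turned spent by 5.5 min, and there the step is not the reason for the share: product is 43.5 % of the charge without the step and 42.4 % with it.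

Readings and results were generated by integration with constants of no real substance; scatter was added.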